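**Strategy**

Dinklagin A is cut at C2–C1′ of the flavanone into 6-bromo-7-hydroxychromone and (2,2-dimethyl-2H-chromen-6-yl)boronic acid, joined by enantioselective conjugate arylation; the prenyl group follows by Stille coupling. The route rests on the pyran ring of the B-ring chromene (O1, C2, C3, C4, C4a, C8a): its O1–C8a bond and cis C3=C4 alkene are the furan ring of benzofuran, which lacks only the Me2C carbon C2. In one operation, reductive cleavage of the vinylic C–O bond of benzofuran-5-ol, addition of the resulting (Z)-vinyllithium to acetone and acid closure insert that carbon and turn the five-membered ring into the six-membered one.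

Key step: step 1

Assumption: the (R)-antipode of t-BuPyOx is taken to give the 2S adduct, since the (S)-ligand arylates cyclic enones on the face that corresponds to 2R in a chromone; 1 and 7 are treated as catalogue compounds.

**Route**

Step 1
Reactants: 1 benzofuran-5-ol
Product: 4 2,2-dimethyl-2H-chromen-6-ol, via (Z)-vinyllithium bis(phenoxide) 2 (not isolated), via (Z)-enetriol 3 (not isolated)
Conditions: n-BuLi, THF, −78 °C; Li powder, DTBB (4,4′-di-tert-butylbiphenyl, 10 mol %), 0 °C to rt; acetone, −78 °C; then aq. H3PO4, toluene, 50 °C, under argon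
Reagents that add atoms: acetone CC(C)=O
Why: Electron transfer from the lithium arenide to the lithium aryloxide of 1 cleaves the vinylic C2–O bond (phenoxide as leaving group) to give the configurationally stable (Z)-vinyllithium 2, which adds to acetone and gives triol 3 on protonation; acid then ionises the tertiary allylic alcohol to an ortho-hydroxy-stabilised allyl cation (a protonated ortho-quinone methide) that the phenol oxygen captures at the tertiary terminus, so that Me2C is formally inserted into the C2–O bond and the furan ring becomes the pyran ring. The closest known reaction type is the arene-catalysed reductive lithiation of benzofuran with carbonyl trapping and acid cyclisation of the resulting (Z)-2-(3-hydroxyalkenyl)phenols to 2H-chromenes. The pyran ring closes by 6-endo-trig O-attack on the allyl cation terminus (equivalently an oxa-6π electrocyclisation of the ortho-quinone methide). No stereocentre is formed. The step needs cleavage of the vinylic and not the aryl C–O bond, retention of the cis alkene geometry and closure at the tertiary carbon: the first is secured by the enol-ether character of that bond and the phenoxide leaving group, the second by the ring origin of the alkene, the third because closure at the benzylic terminus would give a four-membered ring.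

Step 2
Reactants: 4 2,2-dimethyl-2H-chromen-6-ol
Product: 5 2,2-dimethyl-2H-chromen-6-yl trifluoromethanesulfonate
Conditions: PhNTf2, Et3N, DMAP (cat.), CH2Cl2, 0 °C to rt
Reagents that add atoms: N-phenylbis(trifluoromethanesulfonimide) O=S(=O)(N(c1ccccc1)S(=O)(=O)C(F)(F)F)C(F)(F)F
Why: O-sulfonylation of the phenoxide with a mild triflyl donor under basic conditions (aryl triflate formation) should spare the acid-sensitive chromene double bond.

Step 3
Reactants: 5 2,2-dimethyl-2H-chromen-6-yl trifluoromethanesulfonate
Product: 6 (2,2-dimethyl-2H-chromen-6-yl)boronic acid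
Conditions: B2(OH)4, Pd(OAc)2 (cat.), XPhos, KOAc, EtOH, 80 °C
Reagents that add atoms: tetrahydroxydiboron OB(O)B(O)O
Why: Miyaura borylation (oxidative addition of zerovalent palladium into the aryl C–OTf bond, transmetalation with the acetate-activated diboron, reductive elimination) should give the boronic acid directly, the chromene alkene being inert.

Step 4
Reactants: 7 1-(5-bromo-2,4-dihydroxyphenyl)ethan-1-one
Product: 9 6-bromo-7-hydroxy-4H-chromen-4-one, via 6-bromo-2,7-dihydroxychroman-4-one 8 (not isolated)
Conditions: HCO2Et, NaH, THF, 0 °C to rt; then conc. HCl, AcOH, 60 °C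
Reagents that add atoms: ethyl formate CCOC=O
Why: Crossed Claisen condensation of the ketone enolate (formed beside the two phenoxides) with ethyl formate, followed by acid-promoted cyclodehydration of hemiacetal 8, is the classical chromone synthesis and tolerates the aryl bromide.

Step 5
Reactants: 9 6-bromo-7-hydroxy-4H-chromen-4-one; 6 (2,2-dimethyl-2H-chromen-6-yl)boronic acid
Product: 10 (2S)-6-bromo-2-(2,2-dimethyl-2H-chromen-6-yl)-7-hydroxy-2,3-dihydro-4H-chromen-4-one
Conditions: Pd(OCOCF3)2 (5 mol %), (R)-t-BuPyOx [(R)-4-tert-butyl-2-(pyridin-2-yl)-4,5-dihydrooxazole, 6 mol %], NH4PF6 (30 mol %), H2O (5 equiv), ClCH2CH2Cl, 60 °C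
Reagents that add atoms: none
Why: Asymmetric conjugate addition of the arylboronic acid to the chromone (Hayashi–Miyaura-type 1,4-addition under divalent palladium/pyridine-oxazoline catalysis: transmetalation, enantiofacial carbopalladation of C2=C3, protonolysis of the palladium enolate) sets C2, the tert-butyl group of the (R)-ligand steering the aryl group to the face that gives the S configuration, while the aryl bromide stays untouched because the cycle remains at divalent palladium.

Step 6
Reactants: 10 (2S)-6-bromo-2-(2,2-dimethyl-2H-chromen-6-yl)-7-hydroxy-2,3-dihydro-4H-chromen-4-one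
Product: 11 Dinklagin A, (2S)-2-(2,2-dimethyl-2H-chromen-6-yl)-7-hydroxy-6-(3-methylbut-2-en-1-yl)-2,3-dihydro-4H-chromen-4-one
Conditions: Bu3SnCH2CH=CMe2, Pd(PPh3)4 (cat.), 1,4-dioxane, 95 °C
Reagents that add atoms: tributyl(3-methylbut-2-en-1-yl)stannane CCCC[Sn](CCCC)(CCCC)CC=C(C)C
Why: Stille coupling of the aryl bromide with the prenylstannane under neutral conditions (oxidative addition, allyl transfer, reductive elimination at the less hindered α-terminus) should give the linear prenyl group without touching the base-sensitive C2 stereocentre, the free phenol or the chromene.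

**Compound list**

1 | benzofuran-5-ol | Oc1ccc2occc2c1 | starting material
2 | dilithium 2-[(Z)-2-lithioethenyl]benzene-1,4-diolate | [Li]/C=C\c1cc(O[Li])ccc1O[Li] | intermediate
3 | 2-[(Z)-3-hydroxy-3-methylbut-1-en-1-yl]benzene-1,4-diol | CC(C)(O)/C=C\c1cc(O)ccc1O | intermediate
4 | 2,2-dimethyl-2H-chromen-6-ol | CC1(C)C=Cc2cc(O)ccc2O1 | intermediate
5 | 2,2-dimethyl-2H-chromen-6-yl trifluoromethanesulfonate | CC1(C)C=Cc2cc(OS(=O)(=O)C(F)(F)F)ccc2O1 | intermediate
6 | (2,2-dimethyl-2H-chromen-6-yl)boronic acid | CC1(C)C=Cc2cc(B(O)O)ccc2O1 | intermediate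
7 | 1-(5-bromo-2,4-dihydroxyphenyl)ethan-1-one | CC(=O)c1cc(Br)c(O)cc1O | starting material
8 | 6-bromo-2,7-dihydroxy-2,3-dihydro-4H-chromen-4-one (racemic hemiacetal) | O=C1CC(O)Oc2cc(O)c(Br)cc12 | intermediate
9 | 6-bromo-7-hydroxy-4H-chromen-4-one | O=c1ccoc2cc(O)c(Br)cc12 | intermediate
10 | (2S)-6-bromo-2-(2,2-dimethyl-2H-chromen-6-yl)-7-hydroxy-2,3-dihydro-4H-chromen-4-one | Brc1cc2c(cc1O)O[C@H](c1ccc3c(c1)C=CC(C)(C)O3)CC2=O | intermediate
11 | Dinklagin A, (2S)-2-(2,2-dimethyl-2H-chromen-6-yl)-7-hydroxy-6-(3-methylbut-2-en-1-yl)-2,3-dihydro-4H-chromen-4-one | CC(C)=CCc1cc2c(cc1O)O[C@H](c1ccc3c(c1)C=CC(C)(C)O3)CC2=O | target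

**Step count and risks**

Total step count: 6. Longest linear sequence: 5 steps (steps 1, 2, 3, 5 and 6, from 1).

Steps most likely to fail:

1. Step 1. Electron transfer to the anionic, electron-rich aryloxide may be slow, the vinyllithium may deprotonate acetone instead of adding to it, and the electron-rich product may oligomerise during the acid closure. The fallback keeps the five-to-six ring expansion but replaces dissolving-metal reduction and carbonyl addition by transition-metal C–O activation. It sets out from 1, which is converted with 3,4-dihydro-2H-pyran and pyridinium p-toluenesulfonate into 5-(oxan-2-yloxy)-1-benzofuran F1. A nickel-catalysed Kumada-type coupling of the enol-ether C2–O bond with isopropenylmagnesium bromide (NiCl2(PCy3)2, toluene, 80 °C) should open the furan ring to 2-[(Z)-3-methylbuta-1,3-dien-1-yl]-4-(oxan-2-yloxy)phenol F2. TsOH in MeOH should then protonate the diene terminus, close the pyran ring through the same allyl cation and remove the acetal, returning to 4.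

2. Step 5. The arylpalladium species may insert into the electron-rich chromene double bond of 6 or 10 and stall turnover, the electron-rich boronic acid may protodeboronate, the acidic phenol may inhibit the catalyst, and facial discrimination may be incomplete. The fallback sets out from 9, which is protected with MOMCl and i-Pr2NEt as 6-bromo-7-(methoxymethoxy)-4H-chromen-4-one F3. A monovalent-rhodium/chiral-diene-catalysed 1,4-addition of 6 ([RhCl(C2H4)2]2, the antipode of a bicyclo[2.2.2]octadiene ligand that delivers the 2S product, aq. KOH, 1,4-dioxane, 40 °C) should give (2S)-6-bromo-2-(2,2-dimethyl-2H-chromen-6-yl)-7-(methoxymethoxy)-2,3-dihydro-4H-chromen-4-one F4. Dilute HCl in MeOH should remove the acetal and return to 10.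

3. Step 6. Allyl transfer may occur with allylic transposition (bond formation through the γ-carbon, giving the 1,1-dimethylallyl isomer), the acidic phenol may protodestannylate the reagent, and oxidative addition next to the free hydroxyl group may be sluggish. The fallback sets out from 10. Stille coupling with allyltributylstannane (Pd(PPh3)4, 1,4-dioxane, 95 °C), which has no regiochemical ambiguity, should give (2S)-2-(2,2-dimethyl-2H-chromen-6-yl)-7-hydroxy-6-(prop-2-en-1-yl)-2,3-dihydro-4H-chromen-4-one F5. Olefin cross-metathesis with 2-methylbut-2-ene (second-generation Grubbs catalyst, CH2Cl2, 40 °C) should exchange the terminal methylidene for the isopropylidene group, returning to 11.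

Further compounds
F1 | step 1 | 5-(oxan-2-yloxy)-1-benzofuran | O(C1CCCCO1)c1ccc2occc2c1
F2 | step 1 | 2-[(Z)-3-methylbuta-1,3-dien-1-yl]-4-(oxan-2-yloxy)phenol | CC(=C)/C=C\c1cc(OC2CCCCO2)ccc1O
F3 | step 5 | 6-bromo-7-(methoxymethoxy)-4H-chromen-4-one | COCOc1cc2occc(=O)c2cc1Br
F4 | step 5 | (2S)-6-bromo-2-(2,2-dimethyl-2H-chromen-6-yl)-7-(methoxymethoxy)-2,3-dihydro-4H-chromen-4-one | Brc1cc2c(cc1OCOC)O[C@H](c1ccc3c(c1)C=CC(C)(C)O3)CC2=O
F5 | step 6 | (2S)-2-(2,2-dimethyl-2H-chromen-6-yl)-7-hydroxy-6-(prop-2-en-1-yl)-2,3-dihydro-4H-chromen-4-one | C=CCc1cc2c(cc1O)O[C@H](c1ccc3c(c1)C=CC(C)(C)O3)CC2=O
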